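The ratio to start from is how much faster the single-handed free catalyst takes left-handed substrate than right-handed substrate. From it I count turnovers.

| setting | south | flask |
|---|---|---|
| left-handed substrate | 10 mM | 10 mM |
| right-handed substrate | 10 mM | 10 mM |
| partner | 20 mM | 20.0 mM |
| protic impurity | 2.5 mM | 5.00 mM |
| free catalyst | 20 µM | 20 µM |
| remark | run made earlier |  |
| time |  | 6.0 h |

south run (percent of the left-handed substrate and right-handed substrate together charged)

| time / min | right-handed substrate / % | left-handed substrate / % |
|---|---|---|
| 15.0 | 46.4 | 41.1 |
| 30.0 | 44.5 | 35.4 |
| 40.0 | 43.0 | 31.2 |
| 60.0 | 41.1 | 28.5 |
| 80.0 | 39.7 | 24.5 |

(standard deviation of a reading: 0.5 percentage points)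

* whether the excess of right-handed substrate over left-handed substrate among what is left of the two reaches 95% by 6.0 h (yes / no)
* the highest excess of right-handed substrate over left-handed substrate among what is left of the two up to 6.0 h

- free catalyst is single-handed; left-handed substrate and right-handed substrate are mirror images of each other, charged as a racemate, each of them at the stated concentration
- steps that have been proposed: 2 free catalyst -> spent catalyst; partner + free catalyst + right-handed substrate -> free catalyst + right-handed product; left-handed product <-> right-handed product; partner + free catalyst + left-handed substrate -> free catalyst + left-handed product; partner + protic impurity -> quenched reagent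
- no earlier run changes the charge of protic impurity; that part of a forecast is a guess

I read the south table from its last row. Each substrate starts at half the total, and 24.5% left-handed and 39.7% right-handed substrate remain. The ratio of the logarithms of those two falls is the selectivity factor, s = 3.09.

Adding the columns gives the turnovers N, substrate gone per catalyst charged. The first row has 125 and the last 358. The pace reads 8.33 min⁻¹ in the first row and 2.70 min⁻¹ in the last, so it is slower late in the south run.

Now I ask what 95% costs at this s. It needs a share y = 0.174 of the right-handed substrate left. I call the demand D the turnovers the catalyst must make to reach the wanted excess at this s: 911.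

No earlier run varies the protic impurity, so I guess that its whole charge takes partner. The flask then offers 750 turnovers, fewer than D. My answer is no.

The forecast says no, with a top of 40%: “So 95% is unreachable.”

The flask gives no and a top of 40.2%. In the flask at 6.00 h, partner stands at 22.2% of its charge and free catalyst at 33.5% of the catalyst charged. The products there count 544 turnovers, which is 59.8% of D.

    2 free catalyst → spent catalyst (k = 2.30 L mol⁻¹ s⁻¹)
    partner + free catalyst + right-handed substrate → free catalyst + right-handed product (k = 210 L² mol⁻² s⁻¹)
    left-handed product ⇌ right-handed product (k = 2.20 × 10⁻⁵ s⁻¹)
    partner + free catalyst + left-handed substrate → free catalyst + left-handed product (k = 610 L² mol⁻² s⁻¹)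
    partner + protic impurity → quenched reagent (k = 0.0160 L mol⁻¹ s⁻¹)

A neighbour flask differs from the flask in holding 8.0 mM of partner. Its whole partner charge, with none counted as lost to protic impurity, offers 400 turnovers, below D, so I again say no. Computed, its top is 13.3%, and its products at 6.00 h count 234 turnovers.

(The numbers in the tables stem from a simulated flask with made-up constants, and the scatter is random.)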